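## Retrosynthetic overview

1. Target 27 ⇐ kinetic protonation at C5 of the ring A enolate of the bicyclic vinylogous ester 25.
2. Ring A ⇐ Dieckmann-type attack of a C7 enolate on the carbonyl of γ-lactone 23; the freed C2 alcohol then recloses ring B as the cyclic enol ether.
3. Quaternary C3a ⇐ Michael addition (C4–C7 chain) followed by decarboxylative allylation of an allyl lactone-3-carboxylate, allyl entering anti to the aryl group.
4. Fragment union ⇐ aryl Grignard 19 (from bromide 5) + butenolide ester 13 by conjugate addition anti to the methyl group, then enone 18.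
5. Ring order: arene (from phenol) → ring B as a γ-lactone (step 6) → ring A (step 15); all chirality derives from (R)-2-methyloxirane.

Assumption: the target is the (2R,3S,3aR,5S) isomer encoded by the SMILES (2-methyl trans to 3-aryl, 3-aryl trans to 3a-allyl, 5-methoxy cis to 3a-allyl), and the six numbered starting materials are catalogue chemicals.

## Route

Step 1
Reactants: 1 phenol
Product: 2 2,6-dibromophenol
Conditions: NBS (2.0 equiv), diisopropylamine (10 mol %), CH2Cl2, 0 °C to rt
Reagents that add atoms: N-bromosuccinimide, O=C1CCC(=O)N1Br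
Why: Amine-catalysed ortho-selective electrophilic bromination of the phenol stops cleanly at the 2,6-dibromide.

Step 2
Reactants: 2 2,6-dibromophenol
Product: 3 2,6-dimethoxyphenol
Conditions: NaOMe (25 % in MeOH, 6 equiv), CuI (10 mol %), DMF, 110 °C; aq. HCl
Reagents that add atoms: sodium methoxide, [Na+].[O-]C
Why: Copper-catalysed Ullmann-type methoxylation replaces both aryl bromides.

Step 3
Reactants: 3 2,6-dimethoxyphenol
Product: 4 4-bromo-2,6-dimethoxyphenol
Conditions: NBS (1.0 equiv), CHCl3, −40 °C to rt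
Reagents that add atoms: N-bromosuccinimide, O=C1CCC(=O)N1Br
Why: Electrophilic aromatic bromination goes para to the free hydroxyl, the most activated open position.

Step 4
Reactants: 4 4-bromo-2,6-dimethoxyphenol
Product: 5 5-bromo-1,2,3-trimethoxybenzene
Conditions: MeI, K2CO3, acetone, reflux
Reagents that add atoms: iodomethane, CI
Why: Williamson O-methylation of the phenoxide.

Step 5
Reactants: 6 malonic acid; 7 prop-2-en-1-ol
Product: 8 diallyl malonate
Conditions: prop-2-en-1-ol (2.5 equiv in all), p-TsOH·H2O (5 mol %), toluene, reflux, Dean–Stark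
Reagents that add atoms: second equivalent of prop-2-en-1-ol, C=CCO
Why: Twofold Fischer esterification, one molecule of allyl alcohol per carboxyl group, driven by azeotropic removal of water.

Step 6
Reactants: 8 diallyl malonate; 9 (R)-2-methyloxirane
Product: 10 allyl (5R)-5-methyl-2-oxotetrahydrofuran-3-carboxylate
Conditions: NaH (1.05 equiv), THF, 0 °C; then 9, 65 °C (sealed); AcOH
Reagents that add atoms: none
Why: The malonate anion opens the epoxide at CH2 (SN2, stereocentre untouched) and the alkoxide lactonises with loss of allyl alkoxide, so C5 keeps the R configuration of 9.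

Step 7
Reactants: 10 allyl (5R)-5-methyl-2-oxotetrahydrofuran-3-carboxylate
Product: 11 allyl (5R)-5-methyl-2-oxo-3-(phenylselanyl)tetrahydrofuran-3-carboxylate
Conditions: NaH, THF, 0 °C; PhSeCl
Reagents that add atoms: benzeneselenenyl chloride, Cl[Se]c1ccccc1
Why: α-Selenenylation of the malonate-type sodium enolate.

Step 8
Reactants: 11 allyl (5R)-5-methyl-2-oxo-3-(phenylselanyl)tetrahydrofuran-3-carboxylate
Product: 13 allyl (5R)-5-methyl-2-oxo-2,5-dihydrofuran-3-carboxylate, via selenoxide 12 (not isolated)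
Conditions: H2O2 (30 %, 2 equiv), CH2Cl2, 0 °C to rt; used at once
Reagents that add atoms: none
Why: Selenide oxidation and syn-selenoxide elimination; only the ring CH2 carries a β-hydrogen, so the endocyclic alkene forms and C5 is untouched.

Step 9
Reactants: 14 methoxyacetyl chloride
Product: 15 N,2-dimethoxy-N-methylacetamide
Conditions: MeNHOMe·HCl, pyridine (2.2 equiv), CH2Cl2, 0 °C to rt
Reagents that add atoms: N,O-dimethylhydroxylamine hydrochloride, CNOC.Cl
Why: N-Acylation gives the Weinreb amide.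

Step 10
Reactants: 16 methoxyethene; 15 N,2-dimethoxy-N-methylacetamide
Product: 18 1,3-dimethoxybut-3-en-2-one, via 1-methoxyvinyllithium 17 (not isolated)
Conditions: t-BuLi, THF, −78 to 0 °C; then 15, −78 °C; aq. NH4Cl
Reagents that add atoms: none
Why: α-Lithiation of the vinyl ether, then acyl substitution on the Weinreb amide, whose chelated tetrahedral intermediate stops the addition at the ketone.

Step 11
Reactants: 5 5-bromo-1,2,3-trimethoxybenzene; 13 allyl (5R)-5-methyl-2-oxo-2,5-dihydrofuran-3-carboxylate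
Product: 20 allyl (3R,4R,5R)-5-methyl-2-oxo-4-(3,4,5-trimethoxyphenyl)tetrahydrofuran-3-carboxylate, via arylmagnesium bromide 19 (not isolated)
Conditions: Mg, LiCl, THF, rt; then CuBr·SMe2 (10 mol %), 13, THF, −78 °C; aq. NH4Cl
Reagents that add atoms: none
Why: Copper-catalysed conjugate addition of the aryl Grignard to the doubly activated butenolide occurs anti to the C5 methyl group (sets the aryl-bearing centre), and the acidic C3 settles as the all-trans isomer.

Step 12
Reactants: 20 allyl (3R,4R,5R)-5-methyl-2-oxo-4-(3,4,5-trimethoxyphenyl)tetrahydrofuran-3-carboxylate; 18 1,3-dimethoxybut-3-en-2-one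
Product: 21 allyl (3S,4S,5R)-3-(2,4-dimethoxy-3-oxobutyl)-5-methyl-2-oxo-4-(3,4,5-trimethoxyphenyl)tetrahydrofuran-3-carboxylate
Conditions: DBU (10 mol %), MeCN, 0 °C to rt
Reagents that add atoms: none
Why: Base-catalysed Michael addition of the malonate-type C–H acid to the vinyl ketone installs C4–C7; the C3 configuration is erased in step 14 and the new CH(OMe) centre is an epimer mixture corrected in step 16.

Step 13
Reactants: 21 allyl (3S,4S,5R)-3-(2,4-dimethoxy-3-oxobutyl)-5-methyl-2-oxo-4-(3,4,5-trimethoxyphenyl)tetrahydrofuran-3-carboxylate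
Product: 22 allyl (3S,4S,5R)-3-[(Z)-2,4-dimethoxy-3-(triethylsilyloxy)but-3-en-1-yl]-5-methyl-2-oxo-4-(3,4,5-trimethoxyphenyl)tetrahydrofuran-3-carboxylate
Conditions: LiN(SiMe3)2 (1.1 equiv), Et3SiCl (1.5 equiv, present from the start), THF, −78 °C
Reagents that add atoms: chlorotriethylsilane, CC[Si](Cl)(CC)CC
Why: Kinetic, chelation-controlled enolisation on the less hindered CH2OMe side with in situ O-silylation masks the acidic ketone as its Z silyl enol ether.

Step 14
Reactants: 22 allyl (3S,4S,5R)-3-[(Z)-2,4-dimethoxy-3-(triethylsilyloxy)but-3-en-1-yl]-5-methyl-2-oxo-4-(3,4,5-trimethoxyphenyl)tetrahydrofuran-3-carboxylate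
Product: 23 (3R,4S,5R)-3-allyl-3-[(Z)-2,4-dimethoxy-3-(triethylsilyloxy)but-3-en-1-yl]-5-methyl-4-(3,4,5-trimethoxyphenyl)dihydrofuran-2(3H)-one
Conditions: Pd(PPh3)4 (5 mol %), 1,4-dioxane, 80 °C
Reagents that add atoms: none
Why: Tsuji decarboxylative allylation: zerovalent palladium ionises the allyl ester, loss of CO2 gives the lactone enolate, and allylation at that carbon anti to the vicinal aryl group fixes the quaternary centre (allyl trans to aryl).

Step 15
Reactants: 23 (3R,4S,5R)-3-allyl-3-[(Z)-2,4-dimethoxy-3-(triethylsilyloxy)but-3-en-1-yl]-5-methyl-4-(3,4,5-trimethoxyphenyl)dihydrofuran-2(3H)-one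
Product: 25 (2R,3S,3aR)-3a-allyl-5,7-dimethoxy-2-methyl-3-(3,4,5-trimethoxyphenyl)-3,3a,4,5-tetrahydro-1-benzofuran-6(2H)-one as a C5 epimer mixture, via hydroxy diketone 24 (not isolated)
Conditions: Bu4NF (dried, 1.2 equiv), THF, −40 to 0 °C; AcOH; then p-TsOH·H2O (10 mol %), toluene, 4 Å MS, 50 °C
Reagents that add atoms: none
Why: Fluoride releases the regiodefined C7 enolate, which acylates itself on the lactone carbonyl (Dieckmann-type Claisen condensation, ring A); under acid the freed alcohol condenses with the only dione carbonyl within reach of a five-membered ring to give the cyclic vinylogous ester (ring B), leaving C2, C3 and C3a untouched.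

Step 16
Reactants: 25 (2R,3S,3aR)-3a-allyl-5,7-dimethoxy-2-methyl-3-(3,4,5-trimethoxyphenyl)-3,3a,4,5-tetrahydro-1-benzofuran-6(2H)-one (C5 epimer mixture)
Product: 27 (2R,3S,3aR,5S)-3a-allyl-5,7-dimethoxy-2-methyl-3-(3,4,5-trimethoxyphenyl)-3,3a,4,5-tetrahydro-1-benzofuran-6(2H)-one, via lithium enolate 26 (not isolated)
Conditions: LiN(SiMe3)2 (1.1 equiv), THF, −78 °C; then t-BuCO2H in THF, −78 °C; pH 7 buffer
Reagents that add atoms: none
Why: C5 is the only enolisable position, and Zimmerman-type kinetic protonation of the enolate by the bulky acid on the face opposite the pseudoaxial 3a-allyl group places the 5-methoxy group cis to allyl (5S); the 5R epimer is separated and recycled.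

## Compound list

1 | phenol | Oc1ccccc1 | starting material
2 | 2,6-dibromophenol | Oc1c(Br)cccc1Br | intermediate
3 | 2,6-dimethoxyphenol | COc1cccc(OC)c1O | intermediate
4 | 4-bromo-2,6-dimethoxyphenol | COc1cc(Br)cc(OC)c1O | intermediate
5 | 5-bromo-1,2,3-trimethoxybenzene | COc1cc(Br)cc(OC)c1OC | intermediate
6 | malonic acid | OC(=O)CC(=O)O | starting material
7 | prop-2-en-1-ol (allyl alcohol) | C=CCO | starting material
8 | diallyl malonate | C=CCOC(=O)CC(=O)OCC=C | intermediate
9 | (R)-2-methyloxirane | C[C@@H]1CO1 | starting material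
10 | allyl (5R)-5-methyl-2-oxotetrahydrofuran-3-carboxylate (C3 epimers) | C=CCOC(=O)C1C[C@@H](C)OC1=O | intermediate
11 | allyl (5R)-5-methyl-2-oxo-3-(phenylselanyl)tetrahydrofuran-3-carboxylate (C3 epimers) | C=CCOC(=O)C1([Se]c2ccccc2)C[C@@H](C)OC1=O | intermediate
12 | allyl (5R)-5-methyl-2-oxo-3-(phenylseleninyl)tetrahydrofuran-3-carboxylate (selenoxide) | C=CCOC(=O)C1([Se](=O)c2ccccc2)C[C@@H](C)OC1=O | intermediate
13 | allyl (5R)-5-methyl-2-oxo-2,5-dihydrofuran-3-carboxylate | C=CCOC(=O)C1=C[C@@H](C)OC1=O | intermediate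
14 | methoxyacetyl chloride | COCC(=O)Cl | starting material
15 | N,2-dimethoxy-N-methylacetamide | COCC(=O)N(C)OC | intermediate
16 | methoxyethene (methyl vinyl ether) | COC=C | starting material
17 | (1-methoxyethenyl)lithium | [Li]C(=C)OC | intermediate
18 | 1,3-dimethoxybut-3-en-2-one | C=C(OC)C(=O)COC | intermediate
19 | (3,4,5-trimethoxyphenyl)magnesium bromide | COc1cc([Mg]Br)cc(OC)c1OC | intermediate
20 | allyl (3R,4R,5R)-5-methyl-2-oxo-4-(3,4,5-trimethoxyphenyl)tetrahydrofuran-3-carboxylate | C=CCOC(=O)[C@@H]1C(=O)O[C@H](C)[C@H]1c2cc(OC)c(OC)c(OC)c2 | intermediate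
21 | allyl (3S,4S,5R)-3-(2,4-dimethoxy-3-oxobutyl)-5-methyl-2-oxo-4-(3,4,5-trimethoxyphenyl)tetrahydrofuran-3-carboxylate (epimers at the side-chain CH(OMe)) | COCC(=O)C(OC)C[C@@]1(C(=O)O[C@H](C)[C@H]1c2cc(OC)c(OC)c(OC)c2)C(=O)OCC=C | intermediate
22 | allyl (3S,4S,5R)-3-[(Z)-2,4-dimethoxy-3-(triethylsilyloxy)but-3-en-1-yl]-5-methyl-2-oxo-4-(3,4,5-trimethoxyphenyl)tetrahydrofuran-3-carboxylate (epimers at the side-chain CH(OMe)) | CO/C=C(\O[Si](CC)(CC)CC)C(OC)C[C@@]1(C(=O)O[C@H](C)[C@H]1c2cc(OC)c(OC)c(OC)c2)C(=O)OCC=C | intermediate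
23 | (3R,4S,5R)-3-allyl-3-[(Z)-2,4-dimethoxy-3-(triethylsilyloxy)but-3-en-1-yl]-5-methyl-4-(3,4,5-trimethoxyphenyl)dihydrofuran-2(3H)-one (epimers at the side-chain CH(OMe)) | C=CC[C@@]1(C(=O)O[C@H](C)[C@H]1c2cc(OC)c(OC)c(OC)c2)CC(OC)/C(O[Si](CC)(CC)CC)=C/OC | intermediate
24 | (4R)-4-allyl-3-hydroxy-4-[(1S,2R)-2-hydroxy-1-(3,4,5-trimethoxyphenyl)propyl]-2,6-dimethoxycyclohex-2-en-1-one (enol form of the 1,3-diketone, C6 epimers) | C=CC[C@@]1(CC(OC)C(=O)C(OC)=C1O)[C@H](c2cc(OC)c(OC)c(OC)c2)[C@@H](C)O | intermediate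
25 | (2R,3S,3aR)-3a-allyl-5,7-dimethoxy-2-methyl-3-(3,4,5-trimethoxyphenyl)-3,3a,4,5-tetrahydro-1-benzofuran-6(2H)-one (C5 epimer mixture) | C=CC[C@]12CC(OC)C(=O)C(OC)=C1O[C@H](C)[C@H]2c1cc(OC)c(OC)c(OC)c1 | intermediate
26 | lithium (2R,3S,3aR)-3a-allyl-5,7-dimethoxy-2-methyl-3-(3,4,5-trimethoxyphenyl)-2,3,3a,4-tetrahydro-1-benzofuran-6-olate | C=CC[C@]12CC(OC)=C(O[Li])C(OC)=C1O[C@H](C)[C@H]2c1cc(OC)c(OC)c(OC)c1 | intermediate
27 | (2R,3S,3aR,5S)-3a-allyl-5,7-dimethoxy-2-methyl-3-(3,4,5-trimethoxyphenyl)-3,3a,4,5-tetrahydro-1-benzofuran-6(2H)-one | C=CC[C@]12C[C@H](OC)C(=O)C(OC)=C1O[C@H](C)[C@H]2c1cc(OC)c(OC)c(OC)c1 | target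

## Step count and risks

Total step count: 16.
Longest linear sequence: 10 steps (steps 1–4 then 11–16; equally steps 5–8 then 11–16). The third branch (steps 9–10) joins at step 12.

Steps most likely to fail:

Step 14. A malonate-type lactone ester loses CO2 reluctantly, so ionisation may end in protonation instead of allylation. The fallback separates the two events and sets out from 22. Pd(PPh3)4 (cat.) with morpholine in THF at rt transfers the allyl group to the amine and leaves (3S,4S,5R)-3-[(Z)-2,4-dimethoxy-3-(triethylsilyloxy)but-3-en-1-yl]-5-methyl-2-oxo-4-(3,4,5-trimethoxyphenyl)tetrahydrofuran-3-carboxylic acid F1, kept as its morpholinium salt so that the silyl enol ether never meets free acid. Warming in toluene at 90 °C decarboxylates it to (4R,5R)-3-[(Z)-2,4-dimethoxy-3-(triethylsilyloxy)but-3-en-1-yl]-5-methyl-4-(3,4,5-trimethoxyphenyl)dihydrofuran-2(3H)-one F2. Classical enolate alkylation (LiN(SiMe3)2, THF, −78 °C, then allyl bromide), again anti to the aryl group, comes back to the route at 23.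

Step 15. The fluoride-generated enolate may be protonated or may fail to acylate on the hindered lactone carbonyl. The fallback activates the electrophile instead of the nucleophile and sets out from 23. Et3OBF4 in CH2Cl2 (0 °C to rt) O-ethylates the lactone to (3R,4S,5R)-3-allyl-3-[(Z)-2,4-dimethoxy-3-(triethylsilyloxy)but-3-en-1-yl]-2-ethoxy-5-methyl-4-(3,4,5-trimethoxyphenyl)-4,5-dihydro-3H-furan-1-ium tetrafluoroborate F3. Its dialkoxycarbenium carbon is attacked by the tethered silyl enol ether (intramolecular Mukaiyama-type acylation), and the resulting cyclic mixed ketal loses ethanol, so the sequence comes back at 25 with the ring B oxygen never detached.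

Step 16. Substrate-controlled protonation may give a poor 5S : 5R ratio. The fallback moves face selection from the substrate to the reagent and sets out from 25. LiN(SiMe3)2 and Me3SiCl (THF, −78 °C) give (2R,3S,3aR)-3a-allyl-5,7-dimethoxy-2-methyl-6-(trimethylsilyloxy)-3-(3,4,5-trimethoxyphenyl)-2,3,3a,4-tetrahydro-1-benzofuran F4. This isolated silyl dienol ether is protonated with the stoichiometric chiral Brønsted acid BINOL·SnCl4 (toluene, −78 °C; the matched BINOL enantiomer is found on small scale), which comes back at 27.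

## Further compounds

F1 | step 14 | (3S,4S,5R)-3-[(Z)-2,4-dimethoxy-3-(triethylsilyloxy)but-3-en-1-yl]-5-methyl-2-oxo-4-(3,4,5-trimethoxyphenyl)tetrahydrofuran-3-carboxylic acid | CO/C=C(\O[Si](CC)(CC)CC)C(OC)C[C@@]1(C(=O)O[C@H](C)[C@H]1c2cc(OC)c(OC)c(OC)c2)C(=O)O
F2 | step 14 | (4R,5R)-3-[(Z)-2,4-dimethoxy-3-(triethylsilyloxy)but-3-en-1-yl]-5-methyl-4-(3,4,5-trimethoxyphenyl)dihydrofuran-2(3H)-one (C3 epimers) | CO/C=C(\O[Si](CC)(CC)CC)C(OC)CC1C(=O)O[C@H](C)[C@H]1c2cc(OC)c(OC)c(OC)c2
F3 | step 15 | (3R,4S,5R)-3-allyl-3-[(Z)-2,4-dimethoxy-3-(triethylsilyloxy)but-3-en-1-yl]-2-ethoxy-5-methyl-4-(3,4,5-trimethoxyphenyl)-4,5-dihydro-3H-furan-1-ium tetrafluoroborate | C=CC[C@@]1(C(OCC)=[O+][C@H](C)[C@H]1c2cc(OC)c(OC)c(OC)c2)CC(OC)/C(O[Si](CC)(CC)CC)=C/OC.F[B-](F)(F)F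
F4 | step 16 | (2R,3S,3aR)-3a-allyl-5,7-dimethoxy-2-methyl-6-(trimethylsilyloxy)-3-(3,4,5-trimethoxyphenyl)-2,3,3a,4-tetrahydro-1-benzofuran | C=CC[C@]12CC(OC)=C(O[Si](C)(C)C)C(OC)=C1O[C@H](C)[C@H]2c1cc(OC)c(OC)c(OC)c1
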